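**Plan**

1. Target numbering used throughout: ring C1 (OAc), C2 (=CH), C3 (=C, bearing C7H2OBz), C4 (OH), C5 (OBz), C6 (OH). The enabling feature is that the only C=C, C2=C3 of the single cyclohexene ring, lies between the two allylic carbinol carbons C1 and C4; cutting it (retro ring-closing metathesis) leaves an open chain C4–C5–C6–C1 in which every carbon is a sugar carbinol and both ends are terminal alkenes.
2. Second cut, C3–C4 (retro Nozaki–Hiyama–Kishi alkenylation): C3, C7 and the methylidene later lost as ethylene come from 2-bromoallyl alcohol; C4 is an aldehyde carbon.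
3. Third cut, back to the ring of methyl α-D-mannopyranoside: C4, C5, C6, C1, C2 are mannose C1–C5; zinc fragmentation of the 6-iodide unmasks the C4 aldehyde and the C2 vinyl group at once.
4. The acyl pattern is written on the pyranoside before it is opened: 2,3-orthobenzoate formation, O4 acetylation and orthoester opening give the O2 benzoate (C5), free O3 (C6) and the O4 acetate (C1). The pyranose ring, the iodide and the ketone level at C4 are the only helpers; no protecting group is carried.
5. Forward order: pyranoside functionalised and opened (steps 1–3), chain extended and benzoylated (4–5), ring closed on the chain that already holds the final acyl pattern (6), C4 oxidised (7) and reduced (8).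
6. Stereochemistry: C1, C5 and C6 are bought (mannose C4, C2, C3); C4 is left unset in the chain and set last on the ring by hydride delivery directed by the C6 hydroxyl (1,3-anti).

Key step: step 6

Remark: the three intermediates between the alkenylation and the oxidation are carried as pairs of epimers at the future C4, which is left undefined in their SMILES, because that centre is erased in step 7 and set in step 8.

**Step 1**
Reactants: 1 methyl α-D-mannopyranoside
Product: 2 methyl 6-deoxy-6-iodo-α-D-mannopyranoside
Conditions: I2, PPh3, imidazole, THF, 65 °C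
Reagents that add atoms: iodine, [I][I]
Why: Garegg–Samuelsson iodination, in which the iodophosphonium/imidazole reagent activates the unhindered primary O6 hydroxyl much faster than the three secondary ones and iodide displaces it by SN2, no stereocenter being touched.

**Step 2**
Reactants: 2 methyl 6-deoxy-6-iodo-α-D-mannopyranoside; 3 trimethyl orthobenzoate; 4 acetic anhydride
Product: 7 methyl 4-O-acetyl-2-O-benzoyl-6-deoxy-6-iodo-α-D-mannopyranoside, via 2,3-orthobenzoate 5 (not isolated), via 4-O-acetyl-2,3-orthobenzoate 6 (not isolated)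
Conditions: PhC(OMe)3, CSA (cat.), MeCN, rt; then Ac2O, pyridine, rt; then 80% aq. AcOH, rt
Reagents that add atoms: trimethyl orthobenzoate (3), COC(OC)(OC)c1ccccc1; acetic anhydride (4), CC(=O)OC(C)=O; water, O
Why: Cyclic orthoester formation picks the cis-2,3-diol (five-membered ring), the remaining O4 hydroxyl is acetylated, and mild acid hydrolysis of the orthoester through its dioxolenium ion should give, as is the rule for pyranoside orthoesters, the ester on the axial oxygen (O2) and the free hydroxyl on the equatorial one (O3), with no stereocenter changed.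

**Step 3**
Reactants: 7 methyl 4-O-acetyl-2-O-benzoyl-6-deoxy-6-iodo-α-D-mannopyranoside
Product: 8 4-O-acetyl-2-O-benzoyl-5,6-dideoxy-D-lyxo-hex-5-enose (used crude)
Conditions: activated Zn dust, THF/H2O (4:1), ultrasound, 40 °C
Reagents that add atoms: none
Why: Bernet–Vasella reductive fragmentation, in which zinc inserts into the C6–I bond, the organozinc expels the ring oxygen from C5 to give the terminal alkene and the hemiacetal anion loses methoxide to give the aldehyde, while mannose C2, C3 and C4 and both esters should survive the near-neutral medium.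

**Step 4**
Reactants: 8 4-O-acetyl-2-O-benzoyl-5,6-dideoxy-D-lyxo-hex-5-enose; 9 2-bromoprop-2-en-1-ol
Product: 10 (3RS,4R,5S,6R)-6-(acetyloxy)-1,3,5-trihydroxy-2-methylideneoct-7-en-4-yl benzoate (both epimers at chain C3 = target C4)
Conditions: CrCl2, NiCl2 (cat.), DMF, rt
Reagents that add atoms: 2-bromoprop-2-en-1-ol (9), OCC(Br)=C
Why: Nozaki–Hiyama–Kishi alkenylation, in which the C–Br bond adds to zerovalent nickel formed in situ, the alkenyl group passes to trivalent chromium and adds to the aldehyde only, tolerating the esters, the allylic acetate and free hydroxyls; the new C4 carbinol centre is not controlled (Felkin–Anh addition anti to the α-benzoyloxy group should favour the 4-epi isomer) and need not be, since step 7 erases it.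

**Step 5**
Reactants: 10 triol (C4 epimers); 11 benzoyl chloride
Product: 12 (3RS,4R,5S,6R)-6-(acetyloxy)-3,5-dihydroxy-2-methylideneoct-7-ene-1,4-diyl dibenzoate (C4 epimers)
Conditions: BzCl, 2,4,6-collidine, CH2Cl2, −40 °C
Reagents that add atoms: benzoyl chloride (11), O=C(Cl)c1ccccc1
Why: Acyl chloride with a hindered pyridine base at low temperature is a primary-selective acylation, so the primary allylic C7 hydroxyl should be benzoylated ahead of the two secondary ones, and the weak base should leave the secondary esters where they are.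

**Step 6**
Reactants: 12 diene diol dibenzoate acetate (C4 epimers)
Product: 13 [(3R,4S,5R,6RS)-3-(acetyloxy)-5-(benzoyloxy)-4,6-dihydroxycyclohex-1-en-1-yl]methyl benzoate (C4 epimers)
Conditions: second-generation Grubbs catalyst RuCl2(=CHPh)(PCy3)(H2IMes) (5 mol %), 1,4-benzoquinone (10 mol %), CH2Cl2 (0.005 M), 40 °C
Reagents that add atoms: none
Why: Ring-closing olefin metathesis by the Chauvin mechanism: the ruthenium benzylidene should exchange onto the monosubstituted vinyl group at C2, the new alkylidene should add across the 1,1-disubstituted alkene at C3 through a ruthenacyclobutane, and cycloreversion should leave the C2=C3 bond and expel ethylene. The closest known reaction type is the RCM of sugar-derived octa-1,7-dienes with one 1,1-disubstituted terminus to trisubstituted carbasugar cyclohexenes, which runs with free hydroxyls and esters on the chain. The six-membered carbocycle closes head to head between the two terminal alkenes of the 1,7-diene, so both alkene carbons become ring atoms and the new double bond is endocyclic and necessarily cis. No stereocenter is formed or touched: C1, C5 and C6 pass through unchanged and both C4 epimers close, which is why C4 did not have to be controlled before this step. The step needs ring closure to beat cross-metathesis oligomerisation and ruthenium hydride isomerisation of the allylic alcohol; high dilution, the gauche-rich conformation of the fully oxygenated four-carbon tether, the free allylic C4 hydroxyl next to the hindered alkene and the loss of ethylene should secure the first, and 1,4-benzoquinone as hydride scavenger the second.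

**Step 7**
Reactants: 13 cyclohexenediol (C4 epimers)
Product: 14 [(3R,4S,5S)-3-(acetyloxy)-5-(benzoyloxy)-4-hydroxy-6-oxocyclohex-1-en-1-yl]methyl benzoate
Conditions: activated MnO2, CH2Cl2, rt
Reagents that add atoms: none
Why: Allylic oxidation with MnO2 acts only on the allylic C4 hydroxyl (the C6 hydroxyl is not allylic) and should turn both C4 epimers into one enone under neutral conditions, with C1, C5 and C6 untouched.

**Step 8**
Reactants: 14 enone
Product: 15 [(3R,4S,5R,6S)-3-(acetyloxy)-5-(benzoyloxy)-4,6-dihydroxycyclohex-1-en-1-yl]methyl benzoate (CNP0169028.1)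
Conditions: Me4NBH(OAc)3, MeCN/AcOH (1:1), −30 °C
Reagents that add atoms: none
Why: Evans–Saksena hydroxyl-directed reduction, in which the C6 hydroxyl exchanges onto boron and delivers hydride to the carbonyl face on its own side, so the C4 hydroxyl should emerge anti to the C6 hydroxyl (1,3-anti, trans to the C5 benzoate, 4S in target numbering); the acidic medium disfavours acyl migration and the reagent should leave the conjugated C=C and the esters alone.

**Compound list**

1 | methyl α-D-mannopyranoside | CO[C@H]1O[C@H](CO)[C@@H](O)[C@H](O)[C@@H]1O | starting material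
2 | methyl 6-deoxy-6-iodo-α-D-mannopyranoside | CO[C@H]1O[C@H](CI)[C@@H](O)[C@H](O)[C@@H]1O | intermediate
3 | trimethyl orthobenzoate | COC(OC)(OC)c1ccccc1 | starting material
4 | acetic anhydride | CC(=O)OC(C)=O | starting material
5 | methyl 6-deoxy-6-iodo-2,3-O-(α-methoxybenzylidene)-α-D-mannopyranoside (orthoester carbon as a mixture) | CO[C@H]1O[C@H](CI)[C@@H](O)[C@@H]2OC(OC)(c3ccccc3)O[C@H]12 | intermediate
6 | methyl 4-O-acetyl-6-deoxy-6-iodo-2,3-O-(α-methoxybenzylidene)-α-D-mannopyranoside (orthoester carbon as a mixture) | CO[C@H]1O[C@H](CI)[C@@H](OC(C)=O)[C@@H]2OC(OC)(c3ccccc3)O[C@H]12 | intermediate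
7 | methyl 4-O-acetyl-2-O-benzoyl-6-deoxy-6-iodo-α-D-mannopyranoside | CO[C@H]1O[C@H](CI)[C@@H](OC(C)=O)[C@H](O)[C@@H]1OC(=O)c1ccccc1 | intermediate
8 | 4-O-acetyl-2-O-benzoyl-5,6-dideoxy-D-lyxo-hex-5-enose, (2S,3S,4R)-4-(acetyloxy)-3-hydroxy-1-oxohex-5-en-2-yl benzoate | C=C[C@@H](OC(C)=O)[C@H](O)[C@H](OC(=O)c1ccccc1)C=O | intermediate
9 | 2-bromoprop-2-en-1-ol | OCC(Br)=C | starting material
10 | (3RS,4R,5S,6R)-6-(acetyloxy)-1,3,5-trihydroxy-2-methylideneoct-7-en-4-yl benzoate (epimer pair at chain C3 = target C4) | C=C[C@@H](OC(C)=O)[C@H](O)[C@H](OC(=O)c1ccccc1)C(O)C(=C)CO | intermediate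
11 | benzoyl chloride | O=C(Cl)c1ccccc1 | starting material
12 | (3RS,4R,5S,6R)-6-(acetyloxy)-3,5-dihydroxy-2-methylideneoct-7-ene-1,4-diyl dibenzoate (epimer pair at chain C3 = target C4) | C=C[C@@H](OC(C)=O)[C@H](O)[C@H](OC(=O)c1ccccc1)C(O)C(=C)COC(=O)c1ccccc1 | intermediate
13 | [(3R,4S,5R,6RS)-3-(acetyloxy)-5-(benzoyloxy)-4,6-dihydroxycyclohex-1-en-1-yl]methyl benzoate (epimer pair at target C4) | CC(=O)O[C@@H]1C=C(COC(=O)c2ccccc2)C(O)[C@@H](OC(=O)c2ccccc2)[C@H]1O | intermediate
14 | [(3R,4S,5S)-3-(acetyloxy)-5-(benzoyloxy)-4-hydroxy-6-oxocyclohex-1-en-1-yl]methyl benzoate | CC(=O)O[C@@H]1C=C(COC(=O)c2ccccc2)C(=O)[C@@H](OC(=O)c2ccccc2)[C@H]1O | intermediate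
15 | [(3R,4S,5R,6S)-3-(acetyloxy)-5-(benzoyloxy)-4,6-dihydroxycyclohex-1-en-1-yl]methyl benzoate (CNP0169028.1) | CC(=O)O[C@@H]1C=C(COC(=O)c2ccccc2)[C@H](O)[C@@H](OC(=O)c2ccccc2)[C@H]1O | target

**Step count and risks**

Total steps: 8. Longest linear sequence: 8 steps (from 1).

Steps most likely to fail:

1. Step 3. What may go wrong: migration of the benzoyl group from O2 to the free O3 hydroxyl, and retro-aldol or elimination of the open-chain α-acyloxy-β-hydroxy aldehyde during fragmentation and handling. Fallback: it sets out from 7, whose O3 hydroxyl is silylated (Et3SiOTf, 2,6-lutidine, CH2Cl2, −40 °C) to methyl 4-O-acetyl-2-O-benzoyl-6-deoxy-6-iodo-3-O-triethylsilyl-α-D-mannopyranoside F1. Zinc fragmentation as in step 3 should then give 4-O-acetyl-2-O-benzoyl-5,6-dideoxy-3-O-triethylsilyl-D-lyxo-hex-5-enose F2, in which the migration terminus is blocked. Alkenylation with 9 as in step 4 should give (3RS,4R,5S,6R)-6-(acetyloxy)-1,3-dihydroxy-2-methylidene-5-[(triethylsilyl)oxy]oct-7-en-4-yl benzoate F3, and HF·pyridine (THF/pyridine, 0 °C) should remove the silyl group, so that the fallback comes back to the route at 10.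

2. Step 6. What may go wrong: slow ring closure at the hindered, 1,1-disubstituted and doubly allylic-oxygenated alkene, leaving room for oligomerisation and for ruthenium hydride isomerisation of the allylic alcohol. Fallback: the ring is closed at an unhindered alkene and C7 is added afterwards. It sets out from 8, which is alkenylated with vinyl bromide (CrCl2, cat. NiCl2, DMF, rt) in place of 9 to give (3RS,4R,5S,6R)-6-(acetyloxy)-3,5-dihydroxyocta-1,7-dien-4-yl benzoate F4. RCM with the same catalyst should give (1R,2RS,5R,6S)-5-(acetyloxy)-2,6-dihydroxycyclohex-3-en-1-yl benzoate F5, and MnO2 should give (1S,5R,6S)-5-(acetyloxy)-6-hydroxy-2-oxocyclohex-3-en-1-yl benzoate F6. Morita–Baylis–Hillman hydroxymethylation (aqueous formaldehyde, imidazole, THF/H2O, rt) should place the hydroxymethyl group on C3 to give (1S,5R,6S)-5-(acetyloxy)-6-hydroxy-3-(hydroxymethyl)-2-oxocyclohex-3-en-1-yl benzoate F7. Benzoylation of its primary hydroxyl (BzCl, 2,4,6-collidine, CH2Cl2, −40 °C) brings the fallback back to the route at 14.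

3. Step 8. What may go wrong: hydride delivery to the wrong face (external attack in place of hydroxyl-directed delivery), or sluggish reduction of the conjugated carbonyl. Fallback: reagent control in place of substrate direction. It sets out from 14 and goes straight to 15 by Corey–Bakshi–Shibata reduction (2-methyl-CBS-oxazaborolidine, catecholborane, toluene, −78 °C). The catalyst enantiomer is the one that places hydride on the C4 face syn to O6; this should be the (S)-catalyst if, as with other 2-substituted cyclohex-2-enones, the alkenyl arm acts as the large group. No new compound is made.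

**Further compounds**

F1 | step 3 | methyl 4-O-acetyl-2-O-benzoyl-6-deoxy-6-iodo-3-O-triethylsilyl-α-D-mannopyranoside | CO[C@H]1O[C@H](CI)[C@@H](OC(C)=O)[C@H](O[Si](CC)(CC)CC)[C@@H]1OC(=O)c1ccccc1
F2 | step 3 | 4-O-acetyl-2-O-benzoyl-5,6-dideoxy-3-O-triethylsilyl-D-lyxo-hex-5-enose | C=C[C@@H](OC(C)=O)[C@H](O[Si](CC)(CC)CC)[C@H](OC(=O)c1ccccc1)C=O
F3 | step 3 | (3RS,4R,5S,6R)-6-(acetyloxy)-1,3-dihydroxy-2-methylidene-5-[(triethylsilyl)oxy]oct-7-en-4-yl benzoate | C=C[C@@H](OC(C)=O)[C@H](O[Si](CC)(CC)CC)[C@H](OC(=O)c1ccccc1)C(O)C(=C)CO
F4 | step 6 | (3RS,4R,5S,6R)-6-(acetyloxy)-3,5-dihydroxyocta-1,7-dien-4-yl benzoate | C=C[C@@H](OC(C)=O)[C@H](O)[C@H](OC(=O)c1ccccc1)C(O)C=C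
F5 | step 6 | (1R,2RS,5R,6S)-5-(acetyloxy)-2,6-dihydroxycyclohex-3-en-1-yl benzoate | CC(=O)O[C@@H]1C=CC(O)[C@@H](OC(=O)c2ccccc2)[C@H]1O
F6 | step 6 | (1S,5R,6S)-5-(acetyloxy)-6-hydroxy-2-oxocyclohex-3-en-1-yl benzoate | CC(=O)O[C@@H]1C=CC(=O)[C@@H](OC(=O)c2ccccc2)[C@H]1O
F7 | step 6 | (1S,5R,6S)-5-(acetyloxy)-6-hydroxy-3-(hydroxymethyl)-2-oxocyclohex-3-en-1-yl benzoate | CC(=O)O[C@@H]1C=C(CO)C(=O)[C@@H](OC(=O)c2ccccc2)[C@H]1O
F0 | step 8 | none | none
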